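**Retrosynthetic overview**
1. Target ⇐ its 3-ketone (substrate-controlled axial reduction) ⇐ tetraacetoxy 3,13-dione + vinyl nucleophile (C13–C14 bond, Felkin–Anh control from C12).
2. That methyl ketone ⇐ a dihydropyran enol ether by Woodward cis-oxygenation (C12–O set by the temporary ring C) and exhaustive acetylation.
3. Enol ether ⇐ cyclic methyl ketal by the key photochemical step: 6β-alkoxy radical, 1,5-HAT from C20, O2 capture (C20–O bond).
4. Ketal ⇐ ambreinolide: electrochemical C2–H oxidation then 1,2-carbonyl transposition (ring A, C3); 7-ene → electrochemical allylic oxidation → reduction → hydration (ring B, C6 and C8).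
5. Ambreinolide ⇐ (−)-sclareol: rings A and B (C5, C8, C9, C10) are bought and no carbocycle is built; a temporary oxygen ring C (δ-lactone → cyclic ketal → dihydropyran) is closed in steps 2, 7 and 8 and opened in step 13.

Assumption: natural (−)-sclareol, (13R)-labd-14-ene-8α,13-diol, is the commercial chiral starting material; labdane numbering is used (side chain C11–C16, C20 on C10).

**Route**

Step 1
Reactants: 1 (−)-sclareol
Product: 2 8α-hydroxy-14,15-dinorlabdan-13-one
Conditions: KMnO4, MgSO4, acetone–H2O, 0→20 °C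
Reagents that add atoms: none
Why: Permanganate oxidative cleavage of the vinyl carbinol (α-hydroxy acid, then oxidative decarboxylation) gives the C13 methyl ketone, the classical sclareol degradation, leaving C5, C8, C9 and C10 untouched.

Step 2
Reactants: 2 8α-hydroxy-14,15-dinorlabdan-13-one
Product: 4 ambreinolide (14,15,16-trinorlabdan-13,8α-olide), via hydroxy acid 3 (not isolated)
Conditions: aq. NaOCl, NaOH, 1,4-dioxane, 0→20 °C; then 2 M HCl to pH 2; p-TsOH (cat.), PhMe, 40 °C
Reagents that add atoms: sodium hydroxide ([Na+].[OH-])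
Why: Haloform reaction removes C16 as chloroform (hydroxide supplies the second carboxyl oxygen of 3) and the δ-hydroxy acid lactonises onto the tertiary 8α-OH, tying up 8-O and making the side chain inert for the ring chemistry; no new stereocentre.

Step 3
Reactants: 4 ambreinolide
Product: 5 2-oxoambreinolide
Conditions: quinuclidine (1 equiv), Me4NBF4, HFIP, MeCN, O2 (1 atm), RVC anode/Ni cathode, constant current, 25 °C
Reagents that add atoms: dioxygen (O=O)
Why: Quinuclidine-mediated electrochemical C–H oxidation (anodic quinuclidinium radical cation as HAT agent, O2 trapping) attacks the most hydridic and exposed methylene, C2 of ring A, remote from the deactivating lactone, as known for the lower homologue sclareolide.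

Step 4
Reactants: 5 2-oxoambreinolide
Product: 6 methyl 2-oxo-14,15,16-trinorlabd-7-en-13-oate
Conditions: conc. H2SO4 (0.5 equiv), MeOH, reflux; AgNO3–SiO2 chromatography
Reagents that add atoms: methanol (CO)
Why: Acid-catalysed alkyl–oxygen lactone opening through the tertiary C8 cation, E1 loss of H7 to the endocyclic trisubstituted alkene and Fischer esterification; minor 8(17)- and 8(9)-ene isomers are separated, and C8 is re-made in step 7.

Step 5
Reactants: 6 methyl 2-oxo-14,15,16-trinorlabd-7-en-13-oate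
Product: 7 methyl 2,6-dioxo-14,15,16-trinorlabd-7-en-13-oate
Conditions: Cl4NHPI (20 mol %), pyridine, t-BuOOH, LiClO4, acetone, RVC anode/RVC cathode, constant current, 25 °C
Reagents that add atoms: tert-butyl hydroperoxide (CC(C)(C)OO)
Why: Electrochemical allylic C–H oxidation (anodic tetrachlorophthalimide-N-oxyl as HAT mediator) converts the ring allylic CH2 (C6) into the conjugated enone, as for steroidal 5-enes to 7-ketones; the C2 ketone and the ester are inert.

Step 6
Reactants: 7 methyl 2,6-dioxo-14,15,16-trinorlabd-7-en-13-oate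
Product: 8 methyl 6β-hydroxy-2-oxo-14,15,16-trinorlabd-7-en-13-oate
Conditions: NaBH4, CeCl3·7H2O, MeOH, −78 °C
Reagents that add atoms: none
Why: Luche 1,2-reduction: the cerium-activated enone is reduced in preference to the saturated C2 ketone at −78 °C, and hydride reaches C6 only from the α face because the β face is blocked by the syn-axial C19 and C20 methyls, giving the axial 6β-alcohol.

Step 7
Reactants: 8 methyl 6β-hydroxy-2-oxo-14,15,16-trinorlabd-7-en-13-oate
Product: 10 6β-hydroxy-2-oxoambreinolide, via hydroxy ester 9 (not isolated)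
Conditions: Co(acac)2 (20 mol %), PhSiH3, O2 (1 atm), i-PrOH–THF, 20 °C; then p-TsOH (cat.), PhMe, 50 °C
Reagents that add atoms: dioxygen (O=O)
Why: Mukaiyama hydration: Co–H hydrogen-atom transfer to C7 gives the tertiary C8 radical, oxygenated on the equatorial α face (β face shielded by C20 and the 6β-OH) to restore the natural 8α-OH/8β-Me centre; acid then closes the δ-lactone with loss of methanol.

Step 8
Reactants: 10 6β-hydroxy-2-oxoambreinolide
Product: 12 8α,13-epoxy-6β-hydroxy-13β-methoxy-14,15-dinorlabdan-2-one, via hydroxy diketone 11 (not isolated)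
Conditions: KH (2.2 equiv), THF, 0→20 °C; then CH3Li (1.3 equiv), −78 °C; MeOH quench at −78 °C; then p-TsOH (cat.), MeOH, 3 Å MS, 20 °C
Reagents that add atoms: methyllithium ([Li]C); methanol (CO)
Why: In situ protection of the C2 ketone as its potassium enolate (KH also forms the 6β-alkoxide, and the less acidic lactone stays un-enolised), mono-addition of methyllithium to the lactone (lithium hemiketalate stable at −78 °C), then acid-catalysed intramolecular ketalisation give the cyclic methyl ketal, masking the new C13 ketone and keeping 8-O tied; the hindered C2 ketone does not form a dimethyl ketal, and the anomeric C13 centre (axial OMe) is temporary.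

Step 9
Reactants: 12 8α,13-epoxy-6β-hydroxy-13β-methoxy-14,15-dinorlabdan-2-one
Product: 13 8α,13-epoxy-6β-hydroxy-13β-methoxy-14,15-dinorlabd-2-en-2-yl trifluoromethanesulfonate
Conditions: KN(SiMe3)2 (2.2 equiv), THF, −78 °C; PhNTf2 (1.1 equiv), −78→0 °C
Reagents that add atoms: N-phenylbis(trifluoromethanesulfonimide) (O=S(=O)(N(c1ccccc1)S(=O)(=O)C(F)(F)F)C(F)(F)F)
Why: Kinetic enolisation of the only ketone toward C3 (axial 3α-H; C1 is shielded by C11 and C20, as 2-oxo-5α-steroids enolise toward C3) and enolate O-triflation; the hindered 6β-alkoxide is not triflated.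

Step 10
Reactants: 13 8α,13-epoxy-6β-hydroxy-13β-methoxy-14,15-dinorlabd-2-en-2-yl trifluoromethanesulfonate
Product: 15 8α,13-epoxy-6β-hydroxy-13β-methoxy-14,15-dinorlabdan-3-one, via morpholine enamine 14 (not isolated)
Conditions: Pd(OAc)2 (10 mol %), P(2-furyl)3, norbornene (50 mol %), N-(benzoyloxy)morpholine, Cs2CO3, i-PrOH, 1,4-dioxane, 90 °C; then AcOH–NaOAc buffer (pH 5), THF–H2O, 20 °C
Reagents that add atoms: N-(benzoyloxy)morpholine (O=C(ON1CCOCC1)c1ccccc1); water (O)
Why: Palladium/norbornene (Catellani-type) 1,2-carbonyl transposition: oxidative addition of zerovalent palladium to the alkenyl triflate, norbornene-relayed C3–H palladation and amination by the N–O electrophile, ipso termination by hydride from isopropoxide, then hydrolysis of the C3 enamine (the morpholine unit is present only in 14 and is released again) moves the carbonyl from C2 to C3; no stereocentre is formed and the buffered hydrolysis spares the ketal.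

Step 11
Reactants: 15 8α,13-epoxy-6β-hydroxy-13β-methoxy-14,15-dinorlabdan-3-one
Product: 17 8α,13-epoxy-6β,20-dihydroxy-13β-methoxy-14,15-dinorlabdan-3-one, via C20 hydroperoxide 16 (not isolated)
Conditions: (n-Bu4N)2CeCl6 (5 mol %), NaHCO3, O2 (1 atm), MeCN, 400 nm LEDs, 10 °C, to ca. 70 % conversion; then PPh3, 0 °C
Reagents that add atoms: dioxygen (O=O)
Why: Proposed new method: aerobic cerium-photocatalysed δ-C–H hydroxylation of a free alcohol — the 6β-alkoxide binds tetravalent cerium, ligand-to-metal charge transfer at 400 nm releases the 6β-alkoxy radical, which abstracts H from the 1,3-syn-axial C20 methyl through a six-membered transition state (1,5-HAT); the neopentyl radical (no β-H) is trapped by O2 and the peroxyl radical re-oxidises trivalent cerium to give the hydroperoxide, reduced by PPh3; the two competing syn-axial methyls are polar-deactivated (C19 by the adjacent C3 carbonyl, C17 by the ketal oxygen on C8); closest known chemistry is the Barton nitrite/hypoiodite remote functionalisation of 6β-hydroxy steroids and cerium-LMCT 1,5-HAT δ-amination of alcohols; no stereocentre is formed.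

Step 12
Reactants: 17 8α,13-epoxy-6β,20-dihydroxy-13β-methoxy-14,15-dinorlabdan-3-one
Product: 18 8α,13-epoxy-6β,20-dihydroxy-14,15-dinorlabd-12-en-3-one
Conditions: PPTS (10 mol %), PhMe, 90 °C, 4 Å MS
Reagents that add atoms: none
Why: Acid-catalysed elimination of methanol from the ketal via the tertiary oxocarbenium ion gives the thermodynamically preferred endocyclic dihydropyran enol ether (sclareol-oxide type).

Step 13
Reactants: 18 8α,13-epoxy-6β,20-dihydroxy-14,15-dinorlabd-12-en-3-one
Product: 20 (12R)-12-acetoxy-6β,8α,20-trihydroxy-14,15-dinorlabdane-3,13-dione, via iodo acetate 19 (not isolated)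
Conditions: N-iodosuccinimide, AcOH–CH2Cl2, 0 °C, dark; then AgOAc, AcOH–H2O (19:1), 50 °C
Reagents that add atoms: N-iodosuccinimide (O=C1CCC(=O)N1I); acetic acid (CC(=O)O); water (O)
Why: Woodward cis-oxygenation of the enol ether: iodonium adds axially to C12 from the open α face, acetate caps the C13 oxocarbenium, and silver-assisted displacement of iodide (present only in 19) by the neighbouring acetate (acetoxonium ion) with inversion places oxygen on the β face of C12 (12R); orthoester hydrolysis and hemiketal collapse release the methyl ketone and free 8-OH.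

Step 14
Reactants: 20 (12R)-12-acetoxy-6β,8α,20-trihydroxy-14,15-dinorlabdane-3,13-dione
Product: 21 (12R)-6β,8α,12,20-tetraacetoxy-14,15-dinorlabdane-3,13-dione
Conditions: AcCl (excess), PhNMe2, CH2Cl2, 0→35 °C
Reagents that add atoms: acetyl chloride (CC(=O)Cl)
Why: Exhaustive O-acetylation with acetyl chloride/N,N-dimethylaniline, the standard method for the tertiary 8α-OH of sclareol-derived hydroxy ketones, also esterifies the primary C20-OH and the hindered 6β-OH without epimerising the α-acetoxy ketone; since neither the C3 nor the C13 carbinol exists yet, the acetate pattern of the target is fixed here.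

Step 15
Reactants: 21 (12R)-6β,8α,12,20-tetraacetoxy-14,15-dinorlabdane-3,13-dione
Product: 22 (12R,13S)-6β,8α,12,20-tetraacetoxy-13-hydroxylabd-14-en-3-one
Conditions: CH2=CHTi(OiPr)3 (from CH2=CHMgBr + ClTi(OiPr)3), THF, −78→−20 °C; aq. NH4Cl
Reagents that add atoms: vinyltitanium triisopropoxide (C=C[Ti](OC(C)C)(OC(C)C)OC(C)C)
Why: Chemoselective carbonyl addition of a non-chelating, weakly basic organotitanium reagent: only the unhindered, α-acetoxy-activated C13 methyl ketone reacts (acetates and the neopentyl C3 ketone are spared), and Felkin–Anh control by C12 (C–OAc anti to the incoming vinyl, attack past H) sets C13 as S.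

Step 16
Reactants: 22 (12R,13S)-6β,8α,12,20-tetraacetoxy-13-hydroxylabd-14-en-3-one
Product: 23 (12R,13S)-6β,8α,12,20-tetraacetoxylabd-14-ene-3α,13-diol (target)
Conditions: KBH(s-Bu)3 (K-Selectride), THF, −78 °C; aq. NH4Cl
Reagents that add atoms: none
Why: Hindered trialkylborohydride reduction: equatorial hydride delivery to the 4,4-dimethyl-3-ketone gives the axial 3α-alcohol (3R) under substrate control, while acetates, alkene and tertiary alcohol survive at −78 °C.

**Compound list**
1 | (−)-sclareol, (13R)-labd-14-ene-8α,13-diol | C=C[C@](C)(O)CC[C@@H]1[C@@]2(C)CCCC(C)(C)[C@@H]2CC[C@@]1(C)O | starting material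
2 | 8α-hydroxy-14,15-dinorlabdan-13-one | CC(=O)CC[C@@H]1[C@@]2(C)CCCC(C)(C)[C@@H]2CC[C@@]1(C)O | intermediate
3 | 8α-hydroxy-14,15,16-trinorlabdan-13-oic acid | OC(=O)CC[C@@H]1[C@@]2(C)CCCC(C)(C)[C@@H]2CC[C@@]1(C)O | intermediate
4 | ambreinolide (14,15,16-trinorlabdan-13,8α-olide) | O=C1CC[C@@H]2[C@@]3(C)CCCC(C)(C)[C@@H]3CC[C@@]2(C)O1 | intermediate
5 | 2-oxoambreinolide | O=C1CC[C@@H]2[C@@]3(C)CC(=O)CC(C)(C)[C@@H]3CC[C@@]2(C)O1 | intermediate
6 | methyl 2-oxo-14,15,16-trinorlabd-7-en-13-oate | COC(=O)CC[C@@H]1[C@@]2(C)CC(=O)CC(C)(C)[C@@H]2CC=C1C | intermediate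
7 | methyl 2,6-dioxo-14,15,16-trinorlabd-7-en-13-oate | COC(=O)CC[C@@H]1[C@@]2(C)CC(=O)CC(C)(C)[C@@H]2C(=O)C=C1C | intermediate
8 | methyl 6β-hydroxy-2-oxo-14,15,16-trinorlabd-7-en-13-oate | COC(=O)CC[C@@H]1[C@@]2(C)CC(=O)CC(C)(C)[C@@H]2[C@H](O)C=C1C | intermediate
9 | methyl 6β,8α-dihydroxy-2-oxo-14,15,16-trinorlabdan-13-oate | COC(=O)CC[C@@H]1[C@@]2(C)CC(=O)CC(C)(C)[C@@H]2[C@H](O)C[C@@]1(C)O | intermediate
10 | 6β-hydroxy-2-oxoambreinolide | O=C1CC[C@@H]2[C@@]3(C)CC(=O)CC(C)(C)[C@@H]3[C@H](O)C[C@@]2(C)O1 | intermediate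
11 | 6β,8α-dihydroxy-14,15-dinorlabdane-2,13-dione | CC(=O)CC[C@@H]1[C@@]2(C)CC(=O)CC(C)(C)[C@@H]2[C@H](O)C[C@@]1(C)O | intermediate
12 | 8α,13-epoxy-6β-hydroxy-13β-methoxy-14,15-dinorlabdan-2-one | CO[C@]1(C)CC[C@@H]2[C@@]3(C)CC(=O)CC(C)(C)[C@@H]3[C@H](O)C[C@@]2(C)O1 | intermediate
13 | 8α,13-epoxy-6β-hydroxy-13β-methoxy-14,15-dinorlabd-2-en-2-yl trifluoromethanesulfonate | CO[C@]1(C)CC[C@@H]2[C@@]3(C)CC(OS(=O)(=O)C(F)(F)F)=CC(C)(C)[C@@H]3[C@H](O)C[C@@]2(C)O1 | intermediate
14 | 8α,13-epoxy-6β-hydroxy-13β-methoxy-3-morpholino-14,15-dinorlabd-2-ene | CO[C@]1(C)CC[C@@H]2[C@@]3(C)CC=C(N4CCOCC4)C(C)(C)[C@@H]3[C@H](O)C[C@@]2(C)O1 | intermediate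
15 | 8α,13-epoxy-6β-hydroxy-13β-methoxy-14,15-dinorlabdan-3-one | CO[C@]1(C)CC[C@@H]2[C@@]3(C)CCC(=O)C(C)(C)[C@@H]3[C@H](O)C[C@@]2(C)O1 | intermediate
16 | 8α,13-epoxy-20-hydroperoxy-6β-hydroxy-13β-methoxy-14,15-dinorlabdan-3-one | CO[C@]1(C)CC[C@@H]2[C@@]3(COO)CCC(=O)C(C)(C)[C@@H]3[C@H](O)C[C@@]2(C)O1 | intermediate
17 | 8α,13-epoxy-6β,20-dihydroxy-13β-methoxy-14,15-dinorlabdan-3-one | CO[C@]1(C)CC[C@@H]2[C@@]3(CO)CCC(=O)C(C)(C)[C@@H]3[C@H](O)C[C@@]2(C)O1 | intermediate
18 | 8α,13-epoxy-6β,20-dihydroxy-14,15-dinorlabd-12-en-3-one | CC1=CC[C@@H]2[C@@]3(CO)CCC(=O)C(C)(C)[C@@H]3[C@H](O)C[C@@]2(C)O1 | intermediate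
19 | 13β-acetoxy-8α,13-epoxy-6β,20-dihydroxy-12α-iodo-14,15-dinorlabdan-3-one | CC(=O)O[C@]1(C)[C@@H](I)C[C@@H]2[C@@]3(CO)CCC(=O)C(C)(C)[C@@H]3[C@H](O)C[C@@]2(C)O1 | intermediate
20 | (12R)-12-acetoxy-6β,8α,20-trihydroxy-14,15-dinorlabdane-3,13-dione | CC(=O)[C@H](OC(C)=O)C[C@@H]1[C@@]2(CO)CCC(=O)C(C)(C)[C@@H]2[C@H](O)C[C@@]1(C)O | intermediate
21 | (12R)-6β,8α,12,20-tetraacetoxy-14,15-dinorlabdane-3,13-dione | CC(=O)[C@H](OC(C)=O)C[C@@H]1[C@@]2(COC(C)=O)CCC(=O)C(C)(C)[C@@H]2[C@H](OC(C)=O)C[C@@]1(C)OC(C)=O | intermediate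
22 | (12R,13S)-6β,8α,12,20-tetraacetoxy-13-hydroxylabd-14-en-3-one | C=C[C@](C)(O)[C@@H](C[C@@H]1[C@@]2(COC(C)=O)CCC(=O)C(C)(C)[C@@H]2[C@H](OC(C)=O)C[C@@]1(C)OC(C)=O)OC(C)=O | intermediate
23 | (12R,13S)-6β,8α,12,20-tetraacetoxylabd-14-ene-3α,13-diol | C=C[C@](C)(O)[C@@H](C[C@@H]1[C@@]2(COC(C)=O)CC[C@@H](O)C(C)(C)[C@@H]2[C@H](OC(C)=O)C[C@@]1(C)OC(C)=O)OC(C)=O | target

**Totals**
Total step count: 16. Longest linear sequence: 16 (fully linear from 1).

**Three steps most likely to fail**

Step 11 (the new photochemical C20 hydroxylation). The risks are competing 1,5-HAT from the C19 and C17 methyls, which are equally close to the 6β-oxygen, and over-oxidation. The fallback uses known chemistry and sets out from 15. NOCl/pyridine gives the 6β-nitrite ester F1. Barton nitrite photolysis (350 nm light, benzene) under O2 gives the C20 nitrate ester F2 with the 6β-OH restored, by the same 1,5-HAT but with NO/O2 capture. Zn/NH4OAc in MeOH cleaves the nitrate, and the fallback comes back to the route at 17.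

Step 10 (Pd/norbornene carbonyl transposition). The risk is that amination at C3 is next to the quaternary C4. The fallback sets out from 13. Pd(OAc)2/PPh3-catalysed formate reduction (HCO2H, n-Bu3N, DMF) gives the 2-ene F3. mCPBA/NaHCO3 epoxidises the α face (the β face is closed by C19 and C20) to the 2α,3α-epoxide F4. LiEt3BH opens it trans-diaxially at C2 to the 3α,6β-diol F5. Selective aerobic oxidation of the less shielded C3 carbinol (Cu(MeCN)4OTf, 2,2'-bipyridine, ABNO, air) comes back to the route at 15.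

Step 13 (Woodward cis-oxygenation). The risks are facial selectivity and interception of the iodo ketone by the 8-OH. The fallback sets out from 18. Dimethyldioxirane (acetone, −20 °C) epoxidises the enol ether from the α face, and aqueous work-up gives the (12S)-12-hydroxy ketone F6. Mitsunobu inversion (PPh3, DIAD, AcOH) occurs only at this activated α-ketol carbon, because the neopentyl C20-OH, the shielded 6β-OH and the tertiary 8-OH do not undergo SN2. It comes back to the route at 20.

Also at risk, though less so: the alkene regiochemistry in step 4, the enolate masking of the C2 ketone in step 8 and the Felkin–Anh selectivity in step 15.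

**Further compounds**
F1 | step 11 | 8α,13-epoxy-13β-methoxy-3-oxo-14,15-dinorlabdan-6β-yl nitrite | CO[C@]1(C)CC[C@@H]2[C@@]3(C)CCC(=O)C(C)(C)[C@@H]3[C@H](ON=O)C[C@@]2(C)O1
F2 | step 11 | 8α,13-epoxy-6β-hydroxy-13β-methoxy-3-oxo-14,15-dinorlabdan-20-yl nitrate | CO[C@]1(C)CC[C@@H]2[C@@]3(CO[N+](=O)[O-])CCC(=O)C(C)(C)[C@@H]3[C@H](O)C[C@@]2(C)O1
F3 | step 10 | 8α,13-epoxy-13β-methoxy-14,15-dinorlabd-2-en-6β-ol | CO[C@]1(C)CC[C@@H]2[C@@]3(C)CC=CC(C)(C)[C@@H]3[C@H](O)C[C@@]2(C)O1
F4 | step 10 | 2α,3α:8α,13-diepoxy-13β-methoxy-14,15-dinorlabdan-6β-ol | CO[C@]1(C)CC[C@@H]2[C@@]3(C)C[C@H]4O[C@H]4C(C)(C)[C@@H]3[C@H](O)C[C@@]2(C)O1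
F5 | step 10 | 8α,13-epoxy-13β-methoxy-14,15-dinorlabdane-3α,6β-diol | CO[C@]1(C)CC[C@@H]2[C@@]3(C)CC[C@@H](O)C(C)(C)[C@@H]3[C@H](O)C[C@@]2(C)O1
F6 | step 13 | (12S)-6β,8α,12,20-tetrahydroxy-14,15-dinorlabdane-3,13-dione | CC(=O)[C@@H](O)C[C@@H]1[C@@]2(CO)CCC(=O)C(C)(C)[C@@H]2[C@H](O)C[C@@]1(C)O
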